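**Retrosynthetic overview**
- The C3–Br bond is made last, by electrophilic bromination of 5,7-dibromo-6-methoxy-1H-indole at its most nucleophilic position.
- The C2–H comes from hydrolysis and decarboxylation of the corresponding indole-2-carboxylate.
- The pyrrole ring is the only ring formed (the benzene ring is bought): Hemetsberger–Knittel thermolysis of an α-azidocinnamate.
- The key C–C bond (indole C2–C3) joins 3,5-dibromo-4-methoxybenzaldehyde and ethyl azidoacetate in an intermolecular aldol (Knoevenagel-type) condensation; the aldehyde is symmetric, so both ortho C–H positions are equivalent.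
- The aldehyde comes from O-methylation of 3,5-dibromo-4-hydroxybenzaldehyde, and the azidoacetate from ethyl bromoacetate and sodium azide.

Assumption: the target is planar and achiral (no stereocentre), so "single enantiomer" is taken to mean the single constitutional isomer drawn; the only stereo-element in the route is the Z double bond of compound 6.

**Route**

Step 1
Reactants: 1 3,5-dibromo-4-hydroxybenzaldehyde
Product: 2 3,5-dibromo-4-methoxybenzaldehyde
Conditions: MeI (1.5 equiv), K2CO3 (2 equiv), DMF, 40 °C, 6 h
Reagents that add atoms: iodomethane, CI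
Why: Williamson ether synthesis (SN2 O-methylation) of the acidic di-ortho-bromophenoxide, which K2CO3 forms completely while the aldehyde and aryl bromides are untouched.

Step 2
Reactants: 3 ethyl bromoacetate
Product: 4 ethyl azidoacetate
Conditions: NaN3 (1.2 equiv), acetone/H2O (3:1), reflux, 4 h; extracted and used as a crude solution (not distilled, blast shield)
Reagents that add atoms: sodium azide, [Na+].[N-]=[N+]=[N-]
Why: SN2 displacement of the activated α-bromo ester by azide is fast and clean.

Step 3
Reactants: 2 3,5-dibromo-4-methoxybenzaldehyde; 4 ethyl azidoacetate (4 equiv)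
Product: 6 ethyl (Z)-2-azido-3-(3,5-dibromo-4-methoxyphenyl)acrylate, via aldol adduct 5 (not isolated)
Conditions: NaOEt (4 equiv), EtOH, −15 → 0 °C, 4 h; aq NH4Cl
Reagents that add atoms: none
Why: Aldol (Knoevenagel-type) condensation in which the enolate of 4 adds to the electron-poor, non-enolisable aldehyde and E1cB loss of hydroxide from 5 gives the thermodynamically preferred Z alkene (aryl trans to ester); ethoxide matched to the ethyl ester avoids transesterification.

Step 4
Reactants: 6 ethyl (Z)-2-azido-3-(3,5-dibromo-4-methoxyphenyl)acrylate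
Product: 8 ethyl 5,7-dibromo-6-methoxy-1H-indole-2-carboxylate, via 2H-azirine 7 (not isolated)
Conditions: added dropwise to refluxing xylenes (140 °C, 0.05 M), 2 h
Reagents that add atoms: none
Why: Hemetsberger–Knittel indole synthesis, in which thermal loss of N2 gives the azirine/vinyl nitrene that closes onto an ortho C–H; the two ortho positions are equivalent, so only the 5,7-dibromo-6-methoxy isomer can form (direct analogy to 3,4,5-trimethoxybenzaldehyde → 5,6,7-trimethoxyindole-2-carboxylate).

Step 5
Reactants: 8 ethyl 5,7-dibromo-6-methoxy-1H-indole-2-carboxylate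
Product: 9 5,7-dibromo-6-methoxy-1H-indole-2-carboxylic acid
Conditions: NaOH (3 equiv), THF/EtOH/H2O, 60 °C, 3 h; then 1 M HCl to pH 2, filter
Reagents that add atoms: sodium hydroxide, [Na+].[OH-]
Why: Saponification (BAc2 ester hydrolysis) is routine here because the aryl bromides and aryl methyl ether are inert to aqueous hydroxide at 60 °C.

Step 6
Reactants: 9 5,7-dibromo-6-methoxy-1H-indole-2-carboxylic acid
Product: 10 5,7-dibromo-6-methoxy-1H-indole
Conditions: Cu powder (0.3 equiv), quinoline, 210 °C, 1–2 h, Ar; quinoline removed by cold 2 M HCl wash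
Reagents that add atoms: none
Why: Copper-mediated thermal protodecarboxylation of an indole-2-carboxylic acid is the standard finish of a Hemetsberger sequence and is precedented on bromoindole-2-carboxylic acids when the heating time is kept short.

Step 7
Reactants: 10 5,7-dibromo-6-methoxy-1H-indole
Product: 11 3,5,7-tribromo-6-methoxy-1H-indole
Conditions: NBS (1.0 equiv), DMF, 0 °C, dark, 1 h; aq Na2S2O3/NaHCO3; crystallisation or fast column on Et3N-deactivated silica
Reagents that add atoms: N-bromosuccinimide, O=C1CCC(=O)N1Br
Why: Electrophilic aromatic substitution goes to C3, the most nucleophilic indole position (C5 and C7 are already blocked), and one equivalent at 0 °C avoids 2,3-dibromination.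

**Compound list**

1 | 3,5-dibromo-4-hydroxybenzaldehyde | O=Cc1cc(Br)c(O)c(Br)c1 | starting material
2 | 3,5-dibromo-4-methoxybenzaldehyde | COc1c(Br)cc(C=O)cc1Br | intermediate
3 | ethyl bromoacetate | CCOC(=O)CBr | starting material
4 | ethyl azidoacetate | CCOC(=O)CN=[N+]=[N-] | intermediate
5 | ethyl 2-azido-3-(3,5-dibromo-4-methoxyphenyl)-3-hydroxypropanoate (aldol adduct; racemic diastereomer mixture, not isolated) | CCOC(=O)C(N=[N+]=[N-])C(O)c1cc(Br)c(OC)c(Br)c1 | intermediate
6 | ethyl (Z)-2-azido-3-(3,5-dibromo-4-methoxyphenyl)acrylate | CCOC(=O)/C(N=[N+]=[N-])=C/c1cc(Br)c(OC)c(Br)c1 | intermediate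
7 | ethyl 2-(3,5-dibromo-4-methoxyphenyl)-2H-azirine-3-carboxylate (racemic, not isolated) | CCOC(=O)C1=NC1c1cc(Br)c(OC)c(Br)c1 | intermediate
8 | ethyl 5,7-dibromo-6-methoxy-1H-indole-2-carboxylate | CCOC(=O)c1cc2cc(Br)c(OC)c(Br)c2[nH]1 | intermediate
9 | 5,7-dibromo-6-methoxy-1H-indole-2-carboxylic acid | OC(=O)c1cc2cc(Br)c(OC)c(Br)c2[nH]1 | intermediate
10 | 5,7-dibromo-6-methoxy-1H-indole | COc1c(Br)cc2cc[nH]c2c1Br | intermediate
11 | 3,5,7-tribromo-6-methoxy-1H-indole | COc1c(Br)cc2c(Br)c[nH]c2c1Br | target

**Step count**

Total steps: 7. Longest linear sequence: 6 steps (1 → 2 → 6 → 8 → 9 → 10 → 11); step 2 is a one-step side branch.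

**Steps most likely to fail, with fallbacks**

Step 3 (aldol condensation). The azidoacetate enolate decomposes under base, and yields can be low or dehydration incomplete. The fallback sets out from 2 and comes back at 6. Knoevenagel–Doebner condensation of 2 with monoethyl malonate (pyridine, cat. piperidine, 100 °C) gives ethyl (E)-3-(3,5-dibromo-4-methoxyphenyl)acrylate F1. Br2 in CHCl3 at rt adds anti across the alkene to give ethyl (2RS,3SR)-2,3-dibromo-3-(3,5-dibromo-4-methoxyphenyl)propanoate F2. NaN3 (3 equiv) in DMF at rt to 50 °C then replaces the α-bromide and eliminates HBr to give 6. The azide is introduced only after the C–C bond is made, so no base-labile azido enolate is needed.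

Step 6 (decarboxylation). At 210 °C with copper the aryl bromides, especially the one next to N–H, may undergo Ullmann-type coupling or hydrodebromination, and tar can form. The fallback sets out from 8 and comes back at 10, bypassing acid 9. DIBAL-H (THF, −78 → 0 °C) reduces the ester to (5,7-dibromo-6-methoxy-1H-indol-2-yl)methanol F3. MnO2 (CH2Cl2, rt) oxidises this to 5,7-dibromo-6-methoxy-1H-indole-2-carbaldehyde F4. Tsuji–Wilkinson decarbonylation with RhCl(PPh3)3 (1 equiv, toluene, reflux) then gives 10 without harsh copper chemistry.

Step 7 (C3 bromination). Over-bromination to the 2,3-dibromide is possible, and a free N–H 3-bromoindole is sensitive to acid, light and silica. The fallback sets out from 10 and comes back at 11. Bromination with pyridinium tribromide in pyridine at 0 °C is followed, without isolating the free N–H bromoindole, by Boc2O/DMAP/Et3N. This traps the product as tert-butyl 3,5,7-tribromo-6-methoxy-1H-indole-1-carboxylate F5, which is stable to chromatography. K2CO3 in MeOH at rt then removes the Boc group to give 11, isolated by crystallisation.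

**Further compounds**

F1 | step 3 | ethyl (E)-3-(3,5-dibromo-4-methoxyphenyl)acrylate | CCOC(=O)/C=C/c1cc(Br)c(OC)c(Br)c1
F2 | step 3 | ethyl (2RS,3SR)-2,3-dibromo-3-(3,5-dibromo-4-methoxyphenyl)propanoate (racemic, one enantiomer drawn) | CCOC(=O)[C@H](Br)[C@H](Br)c1cc(Br)c(OC)c(Br)c1
F3 | step 6 | (5,7-dibromo-6-methoxy-1H-indol-2-yl)methanol | OCc1cc2cc(Br)c(OC)c(Br)c2[nH]1
F4 | step 6 | 5,7-dibromo-6-methoxy-1H-indole-2-carbaldehyde | O=Cc1cc2cc(Br)c(OC)c(Br)c2[nH]1
F5 | step 7 | tert-butyl 3,5,7-tribromo-6-methoxy-1H-indole-1-carboxylate | COc1c(Br)cc2c(Br)cn(C(=O)OC(C)(C)C)c2c1Br
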